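**Plan**

- Retrosynthesis: the piperidine ring (N1, C2–C6) is cut at N1–C6 and C2–C3 into the N-sulfinyl imine of acetaldehyde (N1=C2 with its methyl group) and a four-carbon 1-methoxy-3-silyloxybutadiene (C3–C6). Before that the side chain (numbered C1' on C6 to C16') is cut at C6–C1' (conjugate addition), C3'–C4' (allylation) and C13'–C14' (epoxide opening).
- Enabling feature: C3 carries the ring oxygen and C4 is a bare CH2. C4 can therefore hold a temporary silyloxy/oxo group that makes C3 the nucleophilic and C6 the electrophilic end of the diene. The 4-oxo-5,6-ene formed then activates C6 for the chain, and the C4 oxygen leaves as its enol triflate.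
- Forward: diene and imine are made; the formal aza-Diels–Alder reaction closes the ring and sets C2 and C3; N-Boc activation follows. The chain is built from 11-bromoundec-1-ene and (S)-propylene oxide, joined at C6 by copper-catalysed Grignard addition with triflate trapping, then hydrogenolysis and global deprotection.
- Stereochemistry: C2 from the (S)-tert-butanesulfinyl auxiliary; C3 trans to C2 in the cycloaddition; C6 cis to C2 by axial attack on the N-Boc dihydropyridone; C15' from (S)-propylene oxide; C4' from Brown allylboration.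

Key step: step 5

Assumption: the facial sense in step 5 follows the open, non-chelated model for Lewis-acid-promoted additions to tert-butanesulfinyl imines (attack anti to the tert-butyl group of the s-cis S=O/C=N conformer).
Remark: where C4 is sp2 (compounds 8–11, 25, 26) the descriptor of C3 is R for the same spatial arrangement that is 3S in the target; in 22 the side-chain descriptor reads 4R because boron ranks below carbon.

**Step 1**
Reactants: 1 2-[(tert-butyldimethylsilyl)oxy]-N-methoxy-N-methylacetamide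
Product: 2 1-[(tert-butyldimethylsilyl)oxy]but-3-yn-2-one
Conditions: HC≡CMgBr, THF, −78 to 0 °C; H2O
Reagents that add atoms: ethynylmagnesium bromide, C#C[Mg]Br
Why: Weinreb ketone synthesis, in which the chelated tetrahedral adduct of the N-methoxy-N-methylamide survives until work-up so that the alkynyl Grignard reagent adds only once; no stereocenter is formed.

**Step 2**
Reactants: 2 1-[(tert-butyldimethylsilyl)oxy]but-3-yn-2-one
Product: 3 (E)-1-[(tert-butyldimethylsilyl)oxy]-4-methoxybut-3-en-2-one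
Conditions: MeOH, DABCO (10 mol%), CH2Cl2, 0 °C to rt
Reagents that add atoms: methanol, CO
Why: base-catalysed oxa-Michael addition of methanol to the terminal ynone should give the thermodynamically preferred (E)-β-methoxy enone; no stereocenter is formed.

**Step 3**
Reactants: 3 (E)-1-[(tert-butyldimethylsilyl)oxy]-4-methoxybut-3-en-2-one
Product: 4 (1Z,3E)-1-[(tert-butyldimethylsilyl)oxy]-4-methoxy-2-[(trimethylsilyl)oxy]buta-1,3-diene
Conditions: TMSOTf, Et3N, Et2O, 0 °C
Reagents that add atoms: trimethylsilyl trifluoromethanesulfonate, C[Si](C)(C)OS(=O)(=O)C(F)(F)F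
Why: silyl enol ether formation by soft enolisation at the only enolisable α-carbon should give the 2-silyloxydiene, the (Z)-enol geometry being the usual one for α-oxygenated ketones; no stereocenter is formed.

**Step 4**
Reactants: 5 (S)-2-methylpropane-2-sulfinamide; 6 acetaldehyde
Product: 7 (S,E)-N-ethylidene-2-methylpropane-2-sulfinamide
Conditions: pyrrolidine (10 mol%), 4 Å molecular sieves, CH2Cl2, rt
Reagents that add atoms: none
Why: amine-catalysed condensation (imine formation) of the sulfinamide with the aldehyde should give the (E)-N-sulfinyl aldimine with the sulfur stereocenter untouched.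

**Step 5**
Reactants: 7 (S,E)-N-ethylidene-2-methylpropane-2-sulfinamide; 4 (1Z,3E)-1-[(tert-butyldimethylsilyl)oxy]-4-methoxy-2-[(trimethylsilyl)oxy]buta-1,3-diene
Product: 10 (2R,3R)-3-[(tert-butyldimethylsilyl)oxy]-2-methyl-2,3-dihydropyridin-4(1H)-one, via sulfinyl Mannich adduct 8 (not isolated), via amino enone 9 (not isolated)
Conditions: TMSOTf (20 mol%), CH2Cl2, −78 °C; then HCl (1 M in MeOH, 2 equiv), 0 °C; then NaHCO3, rt
Reagents that add atoms: none
Why: TMSOTf activates the sulfinyl imine, the oxygen-bearing diene terminus (C3, the β-carbon of the silyl enol ether and vinylogous to the methoxy group) attacks the imine carbon (C2–C3 bond, Mukaiyama–Mannich stage), and after acidic methanolysis of the N–S bond the freed nitrogen closes onto the β-methoxy enone carbon (N1–C6 bond) with loss of methanol, so the whole is a stepwise aza-Diels–Alder (Mannich–Michael) reaction. The closest known reaction type is the Lewis-acid-promoted cyclocondensation of 1-methoxy-3-silyloxydienes, including 4-oxygenated ones, with aldehydes and with chiral imines such as N-sulfinyl imines. The one ring closed is the dihydropyridone, by 6-endo-trig conjugate addition of nitrogen to C6 followed by β-elimination of methoxide. C2 is controlled by the (S)-sulfinyl group, the diene adding to the imine face anti to the tert-butyl group, which should give the R configuration; C3 is set relative to C2 by the anti-selective open Mannich transition state and, being enolisable, can also settle to the 2,3-trans isomer with both substituents pseudo-equatorial. The step needs regioselectivity (C3 as the nucleophile, nitrogen to C6) and survival of the C3 silyl ether; the first is secured by the C4 silyloxy group that polarises the diene, the second by a short, cold acid stage.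

**Step 6**
Reactants: 10 (2R,3R)-3-[(tert-butyldimethylsilyl)oxy]-2-methyl-2,3-dihydropyridin-4(1H)-one
Product: 11 tert-butyl (2R,3R)-3-[(tert-butyldimethylsilyl)oxy]-2-methyl-4-oxo-3,4-dihydropyridine-1(2H)-carboxylate
Conditions: Boc2O, DMAP (10 mol%), Et3N, CH2Cl2, rt
Reagents that add atoms: di-tert-butyl dicarbonate, CC(C)(C)OC(=O)OC(=O)OC(C)(C)C
Why: DMAP-catalysed N-acylation (carbamate formation) of the vinylogous amide should leave both stereocenters untouched and installs the N-acyl group that activates C6 and holds the C2 methyl group pseudoaxial for step 13.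

**Step 7**
Reactants: 12 11-bromoundec-1-ene; 13 (S)-2-methyloxirane
Product: 15 (S)-tetradec-13-en-2-ol, via Grignard reagent 14 (not isolated)
Conditions: Mg, THF; then CuI (10 mol%), 13, −30 to 0 °C; H2O
Reagents that add atoms: none
Why: copper-catalysed epoxide ring opening by the Grignard reagent occurs by SN2 attack at the unsubstituted carbon, so the C15' stereocenter is carried over unchanged from (S)-propylene oxide.

**Step 8**
Reactants: 15 (S)-tetradec-13-en-2-ol
Product: 16 (S)-tert-butyldimethyl(tetradec-13-en-2-yloxy)silane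
Conditions: TBSCl, imidazole, DMF, rt
Reagents that add atoms: tert-butyldimethylsilyl chloride, CC(C)(C)[Si](C)(C)Cl
Why: silyl ether formation protects the secondary alcohol without touching the stereocenter.

**Step 9**
Reactants: 16 (S)-tert-butyldimethyl(tetradec-13-en-2-yloxy)silane
Product: 18 (S)-12-[(tert-butyldimethylsilyl)oxy]tridecanal, via ozonide 17 (not isolated)
Conditions: O3, CH2Cl2, −78 °C; then PPh3, −78 °C to rt
Reagents that add atoms: ozone, [O-][O+]=O
Why: ozonolysis of the terminal alkene with reductive work-up should give the aldehyde one carbon shorter while the silyl ether and the stereocenter stay intact.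

**Step 10**
Reactants: 18 (S)-12-[(tert-butyldimethylsilyl)oxy]tridecanal
Product: 20 (4S,15S)-15-[(tert-butyldimethylsilyl)oxy]hexadec-1-en-4-ol, via borinate ester 19 (not isolated)
Conditions: (+)-Ipc2B(allyl), Et2O, −78 °C; then NaOH, H2O2, 0 °C to rt
Reagents that add atoms: (+)-B-allyldiisopinocampheylborane, C=CCB([C@H]1C[C@H]2C[C@@H]([C@@H]1C)C2(C)C)[C@H]1C[C@H]2C[C@@H]([C@@H]1C)C2(C)C
Why: Brown allylboration through a chair-like six-membered transition state is reagent-controlled, and the (+)-reagent should deliver allyl to the Re face of the unbranched aldehyde and so set the S configuration at C4'.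

**Step 11**
Reactants: 20 (4S,15S)-15-[(tert-butyldimethylsilyl)oxy]hexadec-1-en-4-ol
Product: 21 (4S,15S)-4,15-bis[(tert-butyldimethylsilyl)oxy]hexadec-1-ene
Conditions: TBSCl, imidazole, DMF, 40 °C
Reagents that add atoms: tert-butyldimethylsilyl chloride, CC(C)(C)[Si](C)(C)Cl
Why: silyl ether formation protects the homoallylic alcohol without touching either stereocenter.

**Step 12**
Reactants: 21 (4S,15S)-4,15-bis[(tert-butyldimethylsilyl)oxy]hexadec-1-ene
Product: 23 (4S,15S)-4,15-bis[(tert-butyldimethylsilyl)oxy]-1-iodohexadecane, via alkylborane 22 (not isolated)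
Conditions: 9-BBN, THF, 0 °C to rt; then NaOMe, MeOH, I2, 0 °C
Reagents that add atoms: iodine, II
Why: anti-Markovnikov hydroboration of the terminal alkene followed by base-induced iodinolysis of the primary B–C bond should give the primary iodide without touching the stereocenters.

**Step 13**
Reactants: 23 (4S,15S)-4,15-bis[(tert-butyldimethylsilyl)oxy]-1-iodohexadecane; 11 tert-butyl (2R,3R)-3-[(tert-butyldimethylsilyl)oxy]-2-methyl-4-oxo-3,4-dihydropyridine-1(2H)-carboxylate
Product: 26 tert-butyl (2R,3R,6S)-6-[(4S,15S)-4,15-bis[(tert-butyldimethylsilyl)oxy]hexadecyl]-3-[(tert-butyldimethylsilyl)oxy]-2-methyl-4-[(trifluoromethylsulfonyl)oxy]-3,6-dihydropyridine-1(2H)-carboxylate, via Grignard reagent 24 (not isolated), via magnesium enolate 25 (not isolated)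
Conditions: Mg, THF, rt; then CuBr·SMe2 (20 mol%), 11, THF, −78 °C; then N-(5-chloropyridin-2-yl)bis(trifluoromethanesulfonimide), −78 to 0 °C; H2O
Reagents that add atoms: N-(5-chloropyridin-2-yl)-1,1,1-trifluoro-N-(trifluoromethylsulfonyl)methanesulfonamide, FC(F)(F)S(=O)(=O)N(c1ccc(Cl)cn1)S(=O)(=O)C(F)(F)F
Why: copper-catalysed conjugate addition of the Grignard reagent to the N-acyl-2,3-dihydro-4-pyridone should proceed by axial attack on the half-chair in which A(1,3) strain keeps the C2 methyl group pseudoaxial, which sets C6 cis to C2, and the regiodefined magnesium enolate is trapped on oxygen as the enol triflate.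

**Step 14**
Reactants: 26 tert-butyl (2R,3R,6S)-6-[(4S,15S)-4,15-bis[(tert-butyldimethylsilyl)oxy]hexadecyl]-3-[(tert-butyldimethylsilyl)oxy]-2-methyl-4-[(trifluoromethylsulfonyl)oxy]-3,6-dihydropyridine-1(2H)-carboxylate
Product: 27 tert-butyl (2R,3S,6S)-6-[(4S,15S)-4,15-bis[(tert-butyldimethylsilyl)oxy]hexadecyl]-3-[(tert-butyldimethylsilyl)oxy]-2-methylpiperidine-1-carboxylate
Conditions: H2 (1 atm), 5% Pt/C, Li2CO3, EtOAc, rt
Reagents that add atoms: none
Why: catalytic hydrogenolysis of the enol triflate C–O bond and hydrogenation of the resulting alkene should remove the helper oxygen at C4 without creating or disturbing a stereocenter.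

**Step 15**
Reactants: 27 tert-butyl (2R,3S,6S)-6-[(4S,15S)-4,15-bis[(tert-butyldimethylsilyl)oxy]hexadecyl]-3-[(tert-butyldimethylsilyl)oxy]-2-methylpiperidine-1-carboxylate
Product: 29 (2R,3S,6S)-6-[(4S,15S)-4,15-dihydroxyhexadecyl]-2-methylpiperidin-3-ol, via hydrochloride salt 28 (not isolated)
Conditions: HCl (3 M in MeOH), rt; then aq. NaOH to pH 11
Reagents that add atoms: none
Why: acidic methanolysis (global deprotection) cleaves the three silyl ethers and the Boc carbamate together, and basification frees the amino triol with no stereocenter affected.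

**Compound list**

1 | 2-[(tert-butyldimethylsilyl)oxy]-N-methoxy-N-methylacetamide | CON(C)C(=O)CO[Si](C)(C)C(C)(C)C | starting material
2 | 1-[(tert-butyldimethylsilyl)oxy]but-3-yn-2-one | C#CC(=O)CO[Si](C)(C)C(C)(C)C | intermediate
3 | (E)-1-[(tert-butyldimethylsilyl)oxy]-4-methoxybut-3-en-2-one | CO/C=C/C(=O)CO[Si](C)(C)C(C)(C)C | intermediate
4 | (1Z,3E)-1-[(tert-butyldimethylsilyl)oxy]-4-methoxy-2-[(trimethylsilyl)oxy]buta-1,3-diene | CO/C=C/C(O[Si](C)(C)C)=C/O[Si](C)(C)C(C)(C)C | intermediate
5 | (S)-2-methylpropane-2-sulfinamide | CC(C)(C)[S@](=O)N | starting material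
6 | acetaldehyde | CC=O | starting material
7 | (S,E)-N-ethylidene-2-methylpropane-2-sulfinamide | CC(C)(C)[S@](=O)/N=C/C | intermediate
8 | (S)-N-[(2R,3R,5E)-3-[(tert-butyldimethylsilyl)oxy]-6-methoxy-4-oxohex-5-en-2-yl]-2-methylpropane-2-sulfinamide | CO/C=C/C(=O)[C@H](O[Si](C)(C)C(C)(C)C)[C@@H](C)N[S@@](=O)C(C)(C)C | intermediate
9 | (1E,4R,5R)-5-amino-4-[(tert-butyldimethylsilyl)oxy]-1-methoxyhex-1-en-3-one | CO/C=C/C(=O)[C@H](O[Si](C)(C)C(C)(C)C)[C@@H](C)N | intermediate
10 | (2R,3R)-3-[(tert-butyldimethylsilyl)oxy]-2-methyl-2,3-dihydropyridin-4(1H)-one | C1=CC(=O)[C@H](O[Si](C)(C)C(C)(C)C)[C@@H](C)N1 | intermediate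
11 | tert-butyl (2R,3R)-3-[(tert-butyldimethylsilyl)oxy]-2-methyl-4-oxo-3,4-dihydropyridine-1(2H)-carboxylate | C1=CC(=O)[C@H](O[Si](C)(C)C(C)(C)C)[C@@H](C)N1C(=O)OC(C)(C)C | intermediate
12 | 11-bromoundec-1-ene | C=CCCCCCCCCCBr | starting material
13 | (S)-2-methyloxirane | C[C@H]1CO1 | starting material
14 | undec-10-en-1-ylmagnesium bromide | C=CCCCCCCCCC[Mg]Br | intermediate
15 | (S)-tetradec-13-en-2-ol | C[C@H](O)CCCCCCCCCCC=C | intermediate
16 | (S)-tert-butyldimethyl(tetradec-13-en-2-yloxy)silane | C[C@H](O[Si](C)(C)C(C)(C)C)CCCCCCCCCCC=C | intermediate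
17 | 3-[(11S)-11-[(tert-butyldimethylsilyl)oxy]dodecyl]-1,2,4-trioxolane | C[C@H](O[Si](C)(C)C(C)(C)C)CCCCCCCCCCC1OCOO1 | intermediate
18 | (S)-12-[(tert-butyldimethylsilyl)oxy]tridecanal | C[C@H](O[Si](C)(C)C(C)(C)C)CCCCCCCCCCC=O | intermediate
19 | (4S,15S)-15-[(tert-butyldimethylsilyl)oxy]hexadec-1-en-4-yl diisopinocampheylborinate | C[C@H](O[Si](C)(C)C(C)(C)C)CCCCCCCCCC[C@H](OB([C@H]1C[C@H]2C[C@@H]([C@@H]1C)C2(C)C)[C@H]1C[C@H]2C[C@@H]([C@@H]1C)C2(C)C)CC=C | intermediate
20 | (4S,15S)-15-[(tert-butyldimethylsilyl)oxy]hexadec-1-en-4-ol | C[C@H](O[Si](C)(C)C(C)(C)C)CCCCCCCCCC[C@H](O)CC=C | intermediate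
21 | (4S,15S)-4,15-bis[(tert-butyldimethylsilyl)oxy]hexadec-1-ene | C[C@H](O[Si](C)(C)C(C)(C)C)CCCCCCCCCC[C@H](O[Si](C)(C)C(C)(C)C)CC=C | intermediate
22 | 9-[(4R,15S)-4,15-bis[(tert-butyldimethylsilyl)oxy]hexadecyl]-9-borabicyclo[3.3.1]nonane | C[C@H](O[Si](C)(C)C(C)(C)C)CCCCCCCCCC[C@H](O[Si](C)(C)C(C)(C)C)CCCB1C2CCCC1CCC2 | intermediate
23 | (4S,15S)-4,15-bis[(tert-butyldimethylsilyl)oxy]-1-iodohexadecane | C[C@H](O[Si](C)(C)C(C)(C)C)CCCCCCCCCC[C@H](O[Si](C)(C)C(C)(C)C)CCCI | intermediate
24 | [(4S,15S)-4,15-bis[(tert-butyldimethylsilyl)oxy]hexadecyl]magnesium iodide | C[C@H](O[Si](C)(C)C(C)(C)C)CCCCCCCCCC[C@H](O[Si](C)(C)C(C)(C)C)CCC[Mg]I | intermediate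
25 | tert-butyl (2R,3R,6S)-6-[(4S,15S)-4,15-bis[(tert-butyldimethylsilyl)oxy]hexadecyl]-3-[(tert-butyldimethylsilyl)oxy]-4-[(iodomagnesio)oxy]-2-methyl-3,6-dihydropyridine-1(2H)-carboxylate | C[C@H](O[Si](C)(C)C(C)(C)C)CCCCCCCCCC[C@H](O[Si](C)(C)C(C)(C)C)CCC[C@H]1C=C(O[Mg]I)[C@H](O[Si](C)(C)C(C)(C)C)[C@@H](C)N1C(=O)OC(C)(C)C | intermediate
26 | tert-butyl (2R,3R,6S)-6-[(4S,15S)-4,15-bis[(tert-butyldimethylsilyl)oxy]hexadecyl]-3-[(tert-butyldimethylsilyl)oxy]-2-methyl-4-[(trifluoromethylsulfonyl)oxy]-3,6-dihydropyridine-1(2H)-carboxylate | C[C@H](O[Si](C)(C)C(C)(C)C)CCCCCCCCCC[C@H](O[Si](C)(C)C(C)(C)C)CCC[C@H]1C=C(OS(=O)(=O)C(F)(F)F)[C@H](O[Si](C)(C)C(C)(C)C)[C@@H](C)N1C(=O)OC(C)(C)C | intermediate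
27 | tert-butyl (2R,3S,6S)-6-[(4S,15S)-4,15-bis[(tert-butyldimethylsilyl)oxy]hexadecyl]-3-[(tert-butyldimethylsilyl)oxy]-2-methylpiperidine-1-carboxylate | C[C@H](O[Si](C)(C)C(C)(C)C)CCCCCCCCCC[C@H](O[Si](C)(C)C(C)(C)C)CCC[C@H]1CC[C@H](O[Si](C)(C)C(C)(C)C)[C@@H](C)N1C(=O)OC(C)(C)C | intermediate
28 | (2R,3S,6S)-6-[(4S,15S)-4,15-dihydroxyhexadecyl]-2-methylpiperidin-3-ol hydrochloride | C[C@H](O)CCCCCCCCCC[C@H](O)CCC[C@H]1CC[C@H](O)[C@@H](C)[NH2+]1.[Cl-] | intermediate
29 | (2R,3S,6S)-6-[(4S,15S)-4,15-dihydroxyhexadecyl]-2-methylpiperidin-3-ol | C[C@H](O)CCCCCCCCCC[C@H](O)CCC[C@H]1CC[C@H](O)[C@@H](C)N1 | target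

**Totals**

Total step count: 15. Longest linear sequence: 9 steps (steps 7 to 15).

**Steps most likely to fail**

Step 5. The Mannich stage may show poor simple diastereoselection (2,3-cis/trans mixtures) or a weak facial preference with the oxygen-bearing diene, and the C3 silyl ether may be partly cleaved in the acid stage. The fallback introduces the C3 oxygen after ring formation, under substrate control. It sets out from 7, which is combined under the conditions of step 5 with commercial trans-1-methoxy-3-(trimethylsilyloxy)buta-1,3-diene to give (R)-2-methyl-2,3-dihydropyridin-4(1H)-one F1. N-Acylation with Boc2O and DMAP gives tert-butyl (R)-2-methyl-4-oxo-3,4-dihydropyridine-1(2H)-carboxylate F2. Its lithium enolate (LiN(SiMe3)2, THF, −78 °C) is oxidised with 3-phenyl-2-(phenylsulfonyl)oxaziridine anti to the pseudoaxial C2 methyl group to tert-butyl (2R,3R)-3-hydroxy-2-methyl-4-oxo-3,4-dihydropyridine-1(2H)-carboxylate F3. Silylation with TBSCl and imidazole comes back to the route at 11.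

Step 13. Competing 1,2-addition or proton transfer from C3 may consume the Grignard reagent, and O-sulfonylation of the hindered magnesium enolate may stay incomplete. The fallback separates carbon–carbon bond formation from deoxygenation. It sets out from 23 and 11: the Grignard reagent 24 is converted with CuBr·SMe2 and BF3·OEt2 into the alkylcopper reagent, added to 11 and quenched with water to give tert-butyl (2R,3R,6S)-6-[(4S,15S)-4,15-bis[(tert-butyldimethylsilyl)oxy]hexadecyl]-3-[(tert-butyldimethylsilyl)oxy]-2-methyl-4-oxopiperidine-1-carboxylate F4. Condensation with 4-methylbenzenesulfonohydrazide gives tert-butyl (2R,3R,6S)-6-[(4S,15S)-4,15-bis[(tert-butyldimethylsilyl)oxy]hexadecyl]-3-[(tert-butyldimethylsilyl)oxy]-2-methyl-4-[2-(4-methylphenylsulfonyl)hydrazinylidene]piperidine-1-carboxylate F5. Reduction with catecholborane followed by NaOAc (Caglioti-type deoxygenation) comes back to the route at 27, bypassing 26.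

Step 14. Hydrogenolysis of the allylic C3–O bond may compete at the alkene stage, or reduction of the enol triflate may stall. The fallback replaces surface hydrogenation by hydride transfer and diimide. It sets out from 26, which with Pd(OAc)2, PPh3, HCO2H and Et3N in DMF at 60 °C is reduced to tert-butyl (2R,3S,6S)-6-[(4S,15S)-4,15-bis[(tert-butyldimethylsilyl)oxy]hexadecyl]-3-[(tert-butyldimethylsilyl)oxy]-2-methyl-3,6-dihydropyridine-1(2H)-carboxylate F6. Diimide generated from 4-methylbenzenesulfonohydrazide and NaOAc in refluxing DME/H2O saturates the ring alkene and comes back to the route at 27.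

**Further compounds**

F1 | step 5 | (R)-2-methyl-2,3-dihydropyridin-4(1H)-one | C1=CC(=O)C[C@@H](C)N1
F2 | step 5 | tert-butyl (R)-2-methyl-4-oxo-3,4-dihydropyridine-1(2H)-carboxylate | C1=CC(=O)C[C@@H](C)N1C(=O)OC(C)(C)C
F3 | step 5 | tert-butyl (2R,3R)-3-hydroxy-2-methyl-4-oxo-3,4-dihydropyridine-1(2H)-carboxylate | C1=CC(=O)[C@H](O)[C@@H](C)N1C(=O)OC(C)(C)C
F4 | step 13 | tert-butyl (2R,3R,6S)-6-[(4S,15S)-4,15-bis[(tert-butyldimethylsilyl)oxy]hexadecyl]-3-[(tert-butyldimethylsilyl)oxy]-2-methyl-4-oxopiperidine-1-carboxylate | C[C@H](O[Si](C)(C)C(C)(C)C)CCCCCCCCCC[C@H](O[Si](C)(C)C(C)(C)C)CCC[C@H]1CC(=O)[C@H](O[Si](C)(C)C(C)(C)C)[C@@H](C)N1C(=O)OC(C)(C)C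
F5 | step 13 | tert-butyl (2R,3R,6S)-6-[(4S,15S)-4,15-bis[(tert-butyldimethylsilyl)oxy]hexadecyl]-3-[(tert-butyldimethylsilyl)oxy]-2-methyl-4-[2-(4-methylphenylsulfonyl)hydrazinylidene]piperidine-1-carboxylate | C[C@H](O[Si](C)(C)C(C)(C)C)CCCCCCCCCC[C@H](O[Si](C)(C)C(C)(C)C)CCC[C@H]1CC(=NNS(=O)(=O)c2ccc(C)cc2)[C@H](O[Si](C)(C)C(C)(C)C)[C@@H](C)N1C(=O)OC(C)(C)C
F6 | step 14 | tert-butyl (2R,3S,6S)-6-[(4S,15S)-4,15-bis[(tert-butyldimethylsilyl)oxy]hexadecyl]-3-[(tert-butyldimethylsilyl)oxy]-2-methyl-3,6-dihydropyridine-1(2H)-carboxylate | C[C@H](O[Si](C)(C)C(C)(C)C)CCCCCCCCCC[C@H](O[Si](C)(C)C(C)(C)C)CCC[C@H]1C=C[C@H](O[Si](C)(C)C(C)(C)C)[C@@H](C)N1C(=O)OC(C)(C)C
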